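I began with 8.78%, my floor on the free share, the part of the flask's unused nucleophile not bound as protonated nucleophile.

electrophile 0.050 M; nucleophile 0.0600 M; free base 0.150 M; protic impurity 5.00 mM; time 10 d

    electrophile + nucleophile → acid set free + product (k1 = 0.0013 M⁻¹ s⁻¹)
    nucleophile + acid set free ⇌ protonated nucleophile, settled at all times (K2 = 540 M⁻¹)
    acid set free + free base ⇌ salt of the base (K3 = 16 M⁻¹, k3 = 0.017 M⁻¹ s⁻¹)
    nucleophile + protic impurity → quenched reagent (k4 = 6.8 × 10⁻⁴ M⁻¹ s⁻¹)
    crystals ⇌ product, rate k5*(cs5 - [product]) while solid is left; crystals form when [product] > cs5 (cs5 = 47 mM, k5 = 0.0033 s⁻¹)

* part of the electrophile that has reacted at 10 d
* share of the unused nucleophile that is free and not bound as protonated nucleophile, at 10 d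

- product is meant together with its crystals
- solid, in amounts per volume of the solution: crystals
- run time (flask): 10 d

In the flask, acid meets free base much faster than electrophile meets nucleophile, so I held step 3 at balance. I charged the acid of the whole electrophile to salt of the base and loose acid together, with the free base lowered by that same amount, which left at most 0.0192 M loose, and step 2 turned that into the floor.

Then I worked with x, the fraction of electrophile left. It falls as x(x+s), on a clock of k1 times the electrophile charge, the free share and time. Take s as the nucleophile spare after electrophile and impurity, 0.100 of the electrophile charge. With the floor the clock reads 4.93, and integration leaves 12.5%, so conversion stands above 87.5%.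

For the bound from above, 100% was the plain ceiling. To tighten it, I started at that same x with no time spent and took s as 0.200, leaving the impurity unused. From there salt of the base and loose acid together cannot fall below the acid made minus the unused nucleophile, and with the free base at most as charged this caps the free share at 18.6%. The clock then gives 99.0%.

The forecast said 95.4% and 11.9%, going by “the acid-partition balance and a rough integration of the slowing rate”. Its conversion lay inside my bracket, and its share stood above my floor.

The flask gave 95.3% and 12.0%, a share above the floor. At 10.0 d acid and free base relaxed with a half-life of 0.0568 h, against 2.6 d for nucleophile by step 1, while the other 88.0% of the unused nucleophile sat as protonated nucleophile, its resting state. In the neighbour flask with 0.38 M of free base, the same floor reads 18.9%, and that neighbour showed a free share of 21.6%.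

(The constants used here are made up; no experiment stands behind them.)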